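Per litre of solution I counted one reagent for each solid substrate, an assumption of mine, so the smaller charge, the limiting reagent, caps what can turn over.

- Wednesday's: solid substrate 0.10 M; reagent 0.075 M; run made earlier
- flask: solid substrate 0.10 M; reagent 0.150 M; time 2.5 min

Wednesday's run (percent of the solid substrate charged)

| time / s | target / % | solid product / % |
|---|---|---|
| 10.0 | 16.7 | 0 |
| 15.0 | 23.0 | 0 |
| 20.0 | 35.9 | 0.6 |
| 30.0 | 46.0 | 2.7 |

(each reading ± 1 percentage point)

- for target the solid product is counted in
- as a solid, counted per litre of solution: solid substrate, solid product
- at the start none of the solid substrate is in solution
- dissolved substrate means what is dissolved; the solid is not counted in it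

1. target and solid product together at 2.5 min, in percent of the solid substrate charged
2. concentration of dissolved substrate in solution at 2.5 min, in percent of saturation

For the new flask this gave 100%. I called it the ceiling C, the smaller charge over the solid substrate charged, and took it as my upper bound. On Wednesday's run C was 75.0%.

For a lower bound, a reckoning of mine and no proof, I began from Wednesday's last reading, 46.0% at 30.0 s. At that steady pace I reckoned C for the new flask after 65.2 s, sooner than 2.5 min. But this first answer meant a vanishing solid, so I put it back in and went round once more, letting the rate fall in proportion to what remained. Each 30.0 s then left the fraction that Wednesday's last reading had left, and I kept that pace although the new flask held twice the reagent. This gave 95.4%.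

The forecast said 98%, on the ground that “Doubling the reagent should leave the early rate unchanged but remove the 75% cap”, and it put dissolved substrate at 1% of saturation. Its 98% lay inside my bracket.

The flask gave 90.5%, below my bracket, and dissolved substrate at 0% of saturation.

    solid substrate ⇌ dissolved substrate, rate k1*(cs1 - [dissolved substrate]) while solid is left; crystals form when [dissolved substrate] > cs1 (solubility = 17.0 mM, k = 0.240 s⁻¹)
    dissolved substrate + reagent → target (k = 3.80 L mol⁻¹ s⁻¹)
    solid product ⇌ target, rate k3*(cs3 - [target]) while solid is left; crystals form when [target] > cs3 (solubility = 42.0 mM, k = 0.0800 s⁻¹)
    target ⇌ isomer of the product (K = 3.80, k = 0.00150 s⁻¹)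

At 2.50 min the flask also held 9.53% as isomer of the product, and target plus isomer of the product came to >99.9%, about C. A neighbouring flask with 0.037 M of reagent has C = 37.0%. At 2.50 min that neighbouring flask had 0.0146% of its own reagent charge left, 30.7% as target and 6.25% as isomer of the product, together 36.9%, about C, with 46.0% still solid substrate.

(The numbers in the tables stem from a simulated flask with made-up constants, noise included.)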